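**Plan**

- Cuts, in retrosynthetic order: the C8–prenyl bond (back to a 7-O-(1,1-dimethylallyl) ether, aromatic Claisen shift); the C3–C1′ bond between ring C and ring B (ketone α-arylation); then, together, the aryl–CH2 and aryl–O bonds of the dimethyldihydropyran ring fused to ring B.
- Forward: the dihydropyran ring is built first, on an ortho-chloro iodobenzene (the future ring B), by one palladium/norbornene (Catellani-type) annulation with 4-bromo-2-methylbutan-2-ol. Para-bromination, α-arylation of a purchased chromanone (rings A and C), O-allylation, reduction/re-oxidation and the Claisen shift follow.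
- Enabling feature: in ring B the ether oxygen (on C4′) and the benzylic CH2 (on C3′) sit on adjacent ring carbons, and the oxygen is bound to a carbon carrying two methyl groups and no hydrogen. The pair therefore maps onto the ipso C–I and ortho C–H positions of an aryl iodide, and the palladium alkoxide can only reductively eliminate.
- Helpers: a chlorine on the other ortho carbon (C5′) prevents a second alkylation and then steers the bromination; it is removed by hydrogenolysis in step 5 together with the benzyl group on O7.
- Stereochemistry: C3 is the only stereocentre and is epimerisable. It is set late by asymmetric transfer hydrogenation with dynamic kinetic resolution (RuCl(p-cymene)[(R,R)-TsDPEN], cis-(3R,4R) alcohol), then kept through a non-basic re-oxidation of C4 and a neutral thermal last step.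

Key step: step 1

Remark: the target SMILES is read as the (3R) enantiomer; 1-chloro-2-iodobenzene, 4-bromo-2-methylbutan-2-ol, 7-hydroxychroman-4-one and 2-methylbut-3-en-2-ol are taken as purchasable ("chroman" = 3,4-dihydro-2H-chromene).

**Step 1**
Reactants: 1 1-chloro-2-iodobenzene; 2 4-bromo-2-methylbutan-2-ol
Product: 3 8-chloro-2,2-dimethylchroman
Conditions: Pd(OAc)2 (5 mol%), P(2-furyl)3 (12 mol%), norbornene (2 equiv), Cs2CO3 (3 equiv), 2 (2 equiv), MeCN, 90 °C
Reagents that add atoms: none
Why: Proposed new method: the step is a Catellani-type annulation: zerovalent palladium inserts into the C–I bond of 1, norbornene insertion and ortho C–H palladation give an aryl–norbornyl palladacycle of divalent palladium, and this is alkylated at its aryl carbon by the primary bromide of 2 through a tetravalent palladium intermediate, which forms the aryl–CH2 bond. The arene, now substituted at both ortho positions, expels norbornene by β-carbon elimination, the tethered tertiary alkoxide displaces halide on palladium, and C–O reductive elimination forms the aryl–O bond and returns zerovalent palladium. The closest known reaction types are the palladium/norbornene ortho-alkylation/ipso-amination of aryl iodides with bromoalkylamines, the same catalysis with epoxides as bifunctional partners giving 2,3-dihydrobenzofurans, and the palladium-catalysed intramolecular etherification of aryl halides by tertiary alcohols; new is the 3-bromopropyl tertiary alcohol as partner and the six-membered ether ring. The only ring closed is the dihydropyran ring, closed at the aryl–O bond by reductive elimination from a seven-membered oxapalladacycle (formally a 6-exo attack of the alkoxide on the ipso carbon), and no stereocentre is formed. The step needs a single ortho alkylation, ipso termination by oxygen and reaction at C–I but not C–Cl: the chlorine ortho to iodine leaves only one ortho C–H, forces norbornene out after one alkylation and makes the aryl–palladium bond electron-poor enough for C–O reductive elimination, the carbinol carbon of 2 carries two methyl groups and no hydrogen so that the palladium alkoxide cannot undergo β-hydride elimination, and the triarylphosphine catalyst does not insert into aryl chlorides.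

**Step 2**
Reactants: 3 8-chloro-2,2-dimethylchroman
Product: 4 6-bromo-8-chloro-2,2-dimethylchroman
Conditions: NBS (1.05 equiv), MeCN, 0 °C to rt, dark
Reagents that add atoms: N-bromosuccinimide, O=C1CCC(=O)N1Br
Why: Electrophilic aromatic bromination should go para to the ring oxygen (C6) because the ortho position C8 is occupied by chlorine, and the ionic conditions leave the benzylic C4 methylene alone.

**Step 3**
Reactants: 5 7-hydroxychroman-4-one
Product: 6 7-(benzyloxy)chroman-4-one
Conditions: BnBr (1.1 equiv), K2CO3 (1.5 equiv), acetone, reflux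
Reagents that add atoms: benzyl bromide, BrCc1ccccc1
Why: Williamson etherification of the acidic para-acyl phenol masks O7 for the strongly basic arylation that follows.

**Step 4**
Reactants: 4 6-bromo-8-chloro-2,2-dimethylchroman; 6 7-(benzyloxy)chroman-4-one
Product: 7 rac-7-(benzyloxy)-3-(8-chloro-2,2-dimethylchroman-6-yl)chroman-4-one
Conditions: Pd2(dba)3 (2 mol%), Xantphos (5 mol%), NaOtBu (1.5 equiv), toluene, 80 °C; aq. NH4Cl quench
Reagents that add atoms: none
Why: Palladium-catalysed ketone enolate α-arylation (Buchwald–Hartwig type), a known entry to isoflavanones from 4-chromanones, should join the C3 methylene to the aryl bromide while the bisphosphine catalyst leaves the hindered aryl chloride untouched and the more acidic product enolate resists a second arylation; the new C3 stereocentre forms racemic and is corrected in step 8.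

**Step 5**
Reactants: 7 rac-7-(benzyloxy)-3-(8-chloro-2,2-dimethylchroman-6-yl)chroman-4-one
Product: 9 rac-3-(2,2-dimethylchroman-6-yl)-7-hydroxychroman-4-one, via chlorophenol 8 (not isolated)
Conditions: H2 (1 atm), 10% Pd/C, Et3N (2 equiv), EtOAc/MeOH, rt
Reagents that add atoms: none
Why: Catalytic hydrogenolysis should cleave the benzyl ether and then the aryl C–Cl bond of the temporary blocking group, with Et3N taking up HCl and tempering the catalyst so that the electron-rich aryl ketone is not reduced.

**Step 6**
Reactants: 10 2-methylbut-3-en-2-ol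
Product: 12 tert-butyl (2-methylbut-3-en-2-yl) carbonate, via lithium alkoxide 11 (not isolated)
Conditions: n-BuLi (1.0 equiv), THF, −78 to 0 °C; then Boc2O (1.05 equiv), 0 °C to rt
Reagents that add atoms: di-tert-butyl dicarbonate, CC(C)(C)OC(=O)OC(=O)OC(C)(C)C
Why: Acylation of the tertiary lithium alkoxide by the dicarbonate is the standard preparation of this allylic carbonate.

**Step 7**
Reactants: 9 rac-3-(2,2-dimethylchroman-6-yl)-7-hydroxychroman-4-one; 12 tert-butyl (2-methylbut-3-en-2-yl) carbonate
Product: 13 rac-3-(2,2-dimethylchroman-6-yl)-7-[(2-methylbut-3-en-2-yl)oxy]chroman-4-one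
Conditions: Pd(PPh3)4 (3 mol%), 12 (1.15 equiv), THF, 0 °C
Reagents that add atoms: none
Why: Tsuji–Trost O-allylation: ionisation and decarboxylation of 12 give a 1,1-dimethyl-π-allyl complex of divalent palladium and tert-butoxide, which deprotonates the phenol (far more acidic than C3–H), and the phenoxide should attack the more substituted allyl terminus under kinetic control at low temperature to give the tertiary ether.

**Step 8**
Reactants: 13 rac-3-(2,2-dimethylchroman-6-yl)-7-[(2-methylbut-3-en-2-yl)oxy]chroman-4-one
Product: 14 (3R,4R)-3-(2,2-dimethylchroman-6-yl)-7-[(2-methylbut-3-en-2-yl)oxy]chroman-4-ol (cis)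
Conditions: RuCl(p-cymene)[(R,R)-TsDPEN] (2 mol%), HCO2H (3 equiv)/Et3N (4 equiv), EtOAc, 40 °C
Reagents that add atoms: none
Why: Noyori-type asymmetric transfer hydrogenation under dynamic kinetic resolution, precedented for isoflavanones: Et3N racemises C3 through the enol faster than the slow enantiomer is reduced, and the (R,R)-catalyst delivers hydride to the carbonyl face that gives the (4R) carbinol (aryl ketone model) anti to the C3 aryl group, so only the (3R)-ketone is consumed and the cis-(3R,4R) alcohol should result, the vinyl group and the tertiary allyl ether being inert to the outer-sphere hydride and the amine-buffered medium.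

**Step 9**
Reactants: 14 (3R,4R)-3-(2,2-dimethylchroman-6-yl)-7-[(2-methylbut-3-en-2-yl)oxy]chroman-4-ol
Product: 15 (3R)-3-(2,2-dimethylchroman-6-yl)-7-[(2-methylbut-3-en-2-yl)oxy]chroman-4-one
Conditions: Dess–Martin periodinane (1.3 equiv), CH2Cl2, 0 °C to rt
Reagents that add atoms: none
Why: Dess–Martin oxidation of the benzylic carbinol under non-basic conditions should return the C4 ketone without enolising the now homochiral C3 centre.

**Step 10**
Reactants: 15 (3R)-3-(2,2-dimethylchroman-6-yl)-7-[(2-methylbut-3-en-2-yl)oxy]chroman-4-one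
Product: 17 (3R)-3-(2,2-dimethylchroman-6-yl)-7-hydroxy-8-(3-methylbut-2-en-1-yl)chroman-4-one (target), via dienone 16 (not isolated)
Conditions: toluene (degassed), 110 °C, sealed tube
Reagents that add atoms: none
Why: Aromatic Claisen rearrangement ([3,3] shift of the 1,1-dimethylallyl ether) should deliver the prenyl group to C8, the ortho carbon joined to C7 by the bond of higher π-order (the vinylogous-ester conjugation O1–C8a=C4a–C4=O fixes the C7=C8 double bond), and tautomerisation of the dienone frees the 7-OH, with no acid or base present to disturb the (R) configuration at C3.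

**Compound list**

1 | 1-chloro-2-iodobenzene | Clc1ccccc1I | starting material
2 | 4-bromo-2-methylbutan-2-ol | CC(C)(O)CCBr | starting material
3 | 8-chloro-2,2-dimethylchroman | CC1(C)CCc2cccc(Cl)c2O1 | intermediate
4 | 6-bromo-8-chloro-2,2-dimethylchroman | CC1(C)CCc2cc(Br)cc(Cl)c2O1 | intermediate
5 | 7-hydroxychroman-4-one | O=C1CCOc2cc(O)ccc12 | starting material
6 | 7-(benzyloxy)chroman-4-one | O=C1CCOc2cc(OCc3ccccc3)ccc12 | intermediate
7 | rac-7-(benzyloxy)-3-(8-chloro-2,2-dimethylchroman-6-yl)chroman-4-one | O=C1c2ccc(OCc3ccccc3)cc2OCC1c1cc(Cl)c3c(c1)CCC(C)(C)O3 | intermediate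
8 | rac-3-(8-chloro-2,2-dimethylchroman-6-yl)-7-hydroxychroman-4-one (chlorophenol, not isolated) | O=C1c2ccc(O)cc2OCC1c1cc(Cl)c3c(c1)CCC(C)(C)O3 | intermediate
9 | rac-3-(2,2-dimethylchroman-6-yl)-7-hydroxychroman-4-one | O=C1c2ccc(O)cc2OCC1c1ccc3c(c1)CCC(C)(C)O3 | intermediate
10 | 2-methylbut-3-en-2-ol | C=CC(C)(C)O | starting material
11 | lithium 2-methylbut-3-en-2-olate (not isolated) | C=CC(C)(C)[O-].[Li+] | intermediate
12 | tert-butyl (2-methylbut-3-en-2-yl) carbonate | C=CC(C)(C)OC(=O)OC(C)(C)C | intermediate
13 | rac-3-(2,2-dimethylchroman-6-yl)-7-[(2-methylbut-3-en-2-yl)oxy]chroman-4-one | C=CC(C)(C)Oc1ccc2c(c1)OCC(c1ccc3c(c1)CCC(C)(C)O3)C2=O | intermediate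
14 | (3R,4R)-3-(2,2-dimethylchroman-6-yl)-7-[(2-methylbut-3-en-2-yl)oxy]chroman-4-ol (cis) | C=CC(C)(C)Oc1ccc2c(c1)OC[C@@H](c1ccc3c(c1)CCC(C)(C)O3)[C@H]2O | intermediate
15 | (3R)-3-(2,2-dimethylchroman-6-yl)-7-[(2-methylbut-3-en-2-yl)oxy]chroman-4-one | C=CC(C)(C)Oc1ccc2c(c1)OC[C@@H](c1ccc3c(c1)CCC(C)(C)O3)C2=O | intermediate
16 | (3R)-3-(2,2-dimethylchroman-6-yl)-8-(3-methylbut-2-en-1-yl)-2,3-dihydro-4H-chromene-4,7(8H)-dione (Claisen dienone, not isolated, C8 undefined) | CC(C)=CCC1C(=O)C=CC2=C1OC[C@@H](c1ccc3c(c1)CCC(C)(C)O3)C2=O | intermediate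
17 | (3R)-3-(2,2-dimethylchroman-6-yl)-7-hydroxy-8-(3-methylbut-2-en-1-yl)chroman-4-one | CC(C)=CCc1c(O)ccc2c1OC[C@@H](c1ccc3c(c1)CCC(C)(C)O3)C2=O | target

**Totals and risks**

Total step count: 10. Longest linear sequence: 8 steps (1, 2, 4, 5, 7, 8, 9, 10); steps 3 and 6 are side branches.

Steps most likely to fail:

1. Step 1. The C–O reductive elimination from the arylpalladium alkoxide may be slower than decay of that intermediate (protodepalladation to the open-chain alcohol, return of norbornene), and the bromo alcohol may be consumed by base (oxetane formation, elimination) before it reaches the palladacycle. Fallback with known chemistry, closing the ring at O–CMe2 instead: acid-catalysed condensation of 4-bromophenol with isoprene (85% H3PO4, rt) gives 6-bromo-2,2-dimethylchroman F1. The fallback sets out from 6, which is α-arylated with F1 under the conditions of step 4 to give rac-7-(benzyloxy)-3-(2,2-dimethylchroman-6-yl)chroman-4-one F2. Hydrogenolysis of F2 (H2, Pd/C, EtOAc/MeOH) comes back to the route at 9.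

2. Step 10. Configuration at C3 may be partly lost through thermal enolisation once the acidic phenol is set free, and the allyl shift may divide between C8 and C6. The fallback sets out from 13 and moves the rearrangement ahead of the stereo-setting steps. Heating the racemate (toluene, 110 °C), where the C6 isomer can be removed without stereochemical cost, gives rac-3-(2,2-dimethylchroman-6-yl)-7-hydroxy-8-(3-methylbut-2-en-1-yl)chroman-4-one F3. TIPSCl/imidazole (DMF) gives rac-3-(2,2-dimethylchroman-6-yl)-8-(3-methylbut-2-en-1-yl)-7-(triisopropylsilyloxy)chroman-4-one F4. Transfer hydrogenation as in step 8 gives (3R,4R)-3-(2,2-dimethylchroman-6-yl)-8-(3-methylbut-2-en-1-yl)-7-(triisopropylsilyloxy)chroman-4-ol F5, and Dess–Martin oxidation gives (3R)-3-(2,2-dimethylchroman-6-yl)-8-(3-methylbut-2-en-1-yl)-7-(triisopropylsilyloxy)chroman-4-one F6. TBAF buffered with AcOH (THF, 0 °C) removes the silyl group and comes back at 17.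

3. Step 7. Zerovalent palladium may re-ionise the tertiary aryl ether, with drift to the linear prenyl ether, and the enolisable C3 position may be C-allylated. The fallback sets out from 9: O-propargylation with 3-chloro-3-methylbut-1-yne (K2CO3, KI, CuI cat., acetone, 50 °C) gives rac-3-(2,2-dimethylchroman-6-yl)-7-[(2-methylbut-3-yn-2-yl)oxy]chroman-4-one F7. Semi-hydrogenation (H2, Pd/CaCO3 poisoned with Pb(OAc)2, quinoline, EtOAc) comes back at 13.

**Further compounds**

F1 | step 1 | 6-bromo-2,2-dimethylchroman | CC1(C)CCc2cc(Br)ccc2O1
F2 | step 1 | rac-7-(benzyloxy)-3-(2,2-dimethylchroman-6-yl)chroman-4-one | O=C1c2ccc(OCc3ccccc3)cc2OCC1c1ccc3c(c1)CCC(C)(C)O3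
F3 | step 10 | rac-3-(2,2-dimethylchroman-6-yl)-7-hydroxy-8-(3-methylbut-2-en-1-yl)chroman-4-one | CC(C)=CCc1c(O)ccc2c1OCC(c1ccc3c(c1)CCC(C)(C)O3)C2=O
F4 | step 10 | rac-3-(2,2-dimethylchroman-6-yl)-8-(3-methylbut-2-en-1-yl)-7-(triisopropylsilyloxy)chroman-4-one | CC(C)=CCc1c(O[Si](C(C)C)(C(C)C)C(C)C)ccc2c1OCC(c1ccc3c(c1)CCC(C)(C)O3)C2=O
F5 | step 10 | (3R,4R)-3-(2,2-dimethylchroman-6-yl)-8-(3-methylbut-2-en-1-yl)-7-(triisopropylsilyloxy)chroman-4-ol | CC(C)=CCc1c(O[Si](C(C)C)(C(C)C)C(C)C)ccc2c1OC[C@@H](c1ccc3c(c1)CCC(C)(C)O3)[C@H]2O
F6 | step 10 | (3R)-3-(2,2-dimethylchroman-6-yl)-8-(3-methylbut-2-en-1-yl)-7-(triisopropylsilyloxy)chroman-4-one | CC(C)=CCc1c(O[Si](C(C)C)(C(C)C)C(C)C)ccc2c1OC[C@@H](c1ccc3c(c1)CCC(C)(C)O3)C2=O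
F7 | step 7 | rac-3-(2,2-dimethylchroman-6-yl)-7-[(2-methylbut-3-yn-2-yl)oxy]chroman-4-one | C#CC(C)(C)Oc1ccc2c(c1)OCC(c1ccc3c(c1)CCC(C)(C)O3)C2=O
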